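**Retrosynthetic overview**
1. The oxirane is made last: oxygen is transferred onto the (Z)-C4=C5 olefin of the finished bicyclic lactone from the molecule's own C1 ketone, across the ring (two C–O bonds, sets C4 and C5).
2. The ten-membered carbocycle comes from ring-closing metathesis at C4=C5; the C8 and C13 esters are installed between ring closure and epoxidation.
3. The metathesis diene comes from a Nozaki–Hiyama–Kishi union (C7–C8, sets C8) of a β-bromobutenolide with a keto aldehyde.
4. The butenolide (C6) comes from (E)-2,3-dibromobut-2-ene-1,4-diol by asymmetric vinylation and carbonylative lactonisation (lactone C–O bond); the keto aldehyde (C10) comes from α-methylene-γ-butyrolactone and 4-bromo-2-methylbut-1-ene.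
5. Ring order: butenolide, then ten-membered carbocycle, then oxirane.

Assumption: the target is taken exactly as drawn, i.e. a 4,5-cis-epoxide with 4S,5R,6R,8R,10S. Macrocycles are named with germacrane numbering (C1 ketone, C4 methyl-bearing olefin/epoxide carbon, C6 lactone carbinol, C7=C11 butenolide olefin, C8 ester carbinol, C10 methyl-bearing carbon, C12 lactone carbonyl, C13 the CH2O carbon). The SMILES in the list are authoritative for stereochemistry.

**Step 1**
Reactants: 1 (E)-2,3-dibromobut-2-ene-1,4-diol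
Product: 2 (E)-2,3-dibromo-4-[(tert-butyldimethylsilyl)oxy]but-2-en-1-ol
Conditions: NaH (1.0 equiv), THF, 0 °C; TBSCl (1.0 equiv), rt
Reagents that add atoms: tert-butyldimethylsilyl chloride, CC(C)(C)[Si](C)(C)Cl
Why: O-silylation of the sparingly soluble monosodium alkoxide gives clean monoprotection of the symmetric diol (desymmetrisation), and this silyl ether later decides which bromide can lactonise; no stereocentre is formed.

**Step 2**
Reactants: 2 (E)-2,3-dibromo-4-[(tert-butyldimethylsilyl)oxy]but-2-en-1-ol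
Product: 3 (E)-2,3-dibromo-4-[(tert-butyldimethylsilyl)oxy]but-2-enal
Conditions: Dess–Martin periodinane, NaHCO3, CH2Cl2, 0 °C
Reagents that add atoms: none
Why: Dess–Martin oxidation of the primary allylic alcohol to the enal under buffered, non-isomerising conditions keeps the E olefin geometry.

**Step 3**
Reactants: 3 (E)-2,3-dibromo-4-[(tert-butyldimethylsilyl)oxy]but-2-enal
Product: 4 (3S,4E)-4,5-dibromo-6-[(tert-butyldimethylsilyl)oxy]hexa-1,4-dien-3-ol
Conditions: Zn(CH=CH2)2 (1.5 equiv), (−)-MIB (5 mol %), toluene, −20 °C; H2O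
Reagents that add atoms: divinylzinc, C=C[Zn]C=C
Why: Amino-alcohol-catalysed enantioselective organozinc 1,2-addition; (−)-MIB delivers the vinyl group to the Si face of the enal, setting the carbinol (future C6) as 3S.

**Step 4**
Reactants: 4 (3S,4E)-4,5-dibromo-6-[(tert-butyldimethylsilyl)oxy]hexa-1,4-dien-3-ol
Product: 5 (5S)-4-bromo-3-{[(tert-butyldimethylsilyl)oxy]methyl}-5-ethenylfuran-2(5H)-one
Conditions: PdCl2(PPh3)2 (5 mol %), CO (3 atm), NaOAc, MeCN, 50 °C
Reagents that add atoms: carbon monoxide, [C-]#[O+]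
Why: Palladium-catalysed carbonylative lactonisation (intramolecular alkoxycarbonylation): only the bromide cis to the free carbinol can close the five-membered ring, the lactone C–O bond forms by acyl substitution so C6 keeps its configuration, and the surviving bromide becomes the activated β-bromide of the butenolide.

**Step 5**
Reactants: 6 α-methylene-γ-butyrolactone (3-methylidenedihydrofuran-2(3H)-one)
Product: 7 (3S)-3-methyldihydrofuran-2(3H)-one
Conditions: H2 (100 atm), Ru(OAc)2[(R)-BINAP] (0.5 mol %), CH2Cl2, 50 °C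
Reagents that add atoms: none
Why: Ruthenium–BINAP asymmetric hydrogenation of the exocyclic enoate sets the methyl stereocentre (future C10) as S; the (R)-BINAP antipode is chosen because, as far as I recall, the (S)-ligand gives the (R)-lactone, which should be confirmed by optical rotation.

**Step 6**
Reactants: 7 (3S)-3-methyldihydrofuran-2(3H)-one; 8 4-bromo-2-methylbut-1-ene
Product: 10 (3S)-1-hydroxy-3,7-dimethyloct-7-en-4-one, via 3-methylbut-3-enyllithium 9 (not isolated)
Conditions: 8, t-BuLi (2.1 equiv), Et2O–pentane, −78 °C; then 7, −78 °C; H2O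
Reagents that add atoms: none
Why: Bromine–lithium exchange then nucleophilic acyl substitution on the lactone; the lithium hemiketal holds until quench so a single addition gives the ketone (C1) and frees the C8 oxygen, and the α-stereocentre is not enolised at −78 °C.

**Step 7**
Reactants: 10 (3S)-1-hydroxy-3,7-dimethyloct-7-en-4-one
Product: 11 (3S)-3,7-dimethyl-4-oxooct-7-enal
Conditions: Dess–Martin periodinane, NaHCO3, CH2Cl2, 0 °C
Reagents that add atoms: none
Why: Dess–Martin oxidation of the primary alcohol (open form of the lactol) gives the γ-keto aldehyde without base, so C10 is not epimerised.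

**Step 8**
Reactants: 5 (5S)-4-bromo-3-{[(tert-butyldimethylsilyl)oxy]methyl}-5-ethenylfuran-2(5H)-one; 11 (3S)-3,7-dimethyl-4-oxooct-7-enal
Product: 12 (5S)-3-{[(tert-butyldimethylsilyl)oxy]methyl}-5-ethenyl-4-[(1R,3S)-1-hydroxy-3,7-dimethyl-4-oxooct-7-en-1-yl]furan-2(5H)-one
Conditions: CrCl2 (4 equiv), NiCl2 (2 mol %), chiral oxazoline–sulfonamide ligand (4.4 equiv, antipode directing Si-face attack), Et3N (4.4 equiv), THF, rt; H2O
Reagents that add atoms: none
Why: Ligand-controlled asymmetric Nozaki–Hiyama–Kishi coupling; the alkenylchromium from the β-bromide adds to the aldehyde and not the ketone, and the ligand steers attack to the Si face to set C8 as R.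

**Step 9**
Reactants: 12 (5S)-3-{[(tert-butyldimethylsilyl)oxy]methyl}-5-ethenyl-4-[(1R,3S)-1-hydroxy-3,7-dimethyl-4-oxooct-7-en-1-yl]furan-2(5H)-one
Product: 13 (4Z,6S,8R,10S)-13-[(tert-butyldimethylsilyl)oxy]-8-hydroxy-1-oxogermacra-4,7(11)-dien-12,6-olide
Conditions: second-generation Hoveyda–Grubbs catalyst (10 mol %), toluene (1 mM), 80 °C
Reagents that add atoms: none
Why: Ring-closing metathesis of the vinyl group onto the 1,1-disubstituted olefin closes the ten-membered ring, which under equilibrating conditions takes the less strained cis (Z) trisubstituted olefin; C8–OH is left free because a methacrylate there would divert the catalyst into a seven-membered lactone.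

**Step 10**
Reactants: 13 (4Z,6S,8R,10S)-13-[(tert-butyldimethylsilyl)oxy]-8-hydroxy-1-oxogermacra-4,7(11)-dien-12,6-olide
Product: 14 (4Z,6S,8R,10S)-13-[(tert-butyldimethylsilyl)oxy]-8-(methacryloyloxy)-1-oxogermacra-4,7(11)-dien-12,6-olide
Conditions: methacrylic anhydride, DMAP (cat.), Et3N, CH2Cl2, −20 to 0 °C
Reagents that add atoms: methacrylic anhydride, C=C(C)C(=O)OC(=O)C(C)=C
Why: DMAP-catalysed acylation of the secondary alcohol with retention at C8; it also removes the hydroxyl that would otherwise mask the C1 ketone as a hemiketal in the last step.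

**Step 11**
Reactants: 14 (4Z,6S,8R,10S)-13-[(tert-butyldimethylsilyl)oxy]-8-(methacryloyloxy)-1-oxogermacra-4,7(11)-dien-12,6-olide
Product: 16 (4Z,6S,8R,10S)-13-acetoxy-8-(methacryloyloxy)-1-oxogermacra-4,7(11)-dien-12,6-olide, via the C13 alcohol 15 (not isolated)
Conditions: HF·pyridine, pyridine–THF, 0 °C; then Ac2O, DMAP (cat.), rt (one pot)
Reagents that add atoms: acetic anhydride, CC(=O)OC(C)=O
Why: Fluoride desilylation under non-basic conditions (the γ-hydrogen at C6 is base-sensitive) followed by acetylation of the freed primary alcohol; no stereocentre is involved.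

**Step 12**
Reactants: 16 (4Z,6S,8R,10S)-13-acetoxy-8-(methacryloyloxy)-1-oxogermacra-4,7(11)-dien-12,6-olide
Product: 18 (4S,5R,6R,8R,10S)-13-acetoxy-4,5-epoxy-8-(methacryloyloxy)-1-oxogermacr-7(11)-en-12,6-olide, via the C1 dioxirane 17 (not isolated)
Conditions: KHSO5 (as Oxone, 2KHSO5·KHSO4·K2SO4; 3 equiv), NaHCO3, MeCN–H2O, 0.5 mM, 0 °C to rt
Reagents that add atoms: potassium peroxymonosulfate, [K+].[O-]S(=O)(=O)OO
Why: Proposed new method: peroxymonosulfate converts the substrate's own C1 ketone into dioxirane 17, which sits transannular to C4=C5 and passes one oxygen through a spiro transition state to the ring-interior face of the olefin (the face syn to C7 once H6 eclipses the olefin to avoid allylic 1,3-strain), giving the cis-epoxide 4S,5R, erythro to the C6–O bond, and regenerating the ketone, whereas an external peracid or dioxirane would meet only the exo face and give the 4R,5S isomer; the closest known chemistry is ketone-catalysed dioxirane epoxidation (Shi type) and intramolecular oxidations by dioxiranes generated from tethered ketones, here run at high dilution so that self-delivery beats bimolecular transfer.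

**Compound list**
1 | (E)-2,3-dibromobut-2-ene-1,4-diol | OC/C(Br)=C(\Br)CO | starting material
2 | (E)-2,3-dibromo-4-[(tert-butyldimethylsilyl)oxy]but-2-en-1-ol | OC/C(Br)=C(\Br)CO[Si](C)(C)C(C)(C)C | intermediate
3 | (E)-2,3-dibromo-4-[(tert-butyldimethylsilyl)oxy]but-2-enal | O=C/C(Br)=C(\Br)CO[Si](C)(C)C(C)(C)C | intermediate
4 | (3S,4E)-4,5-dibromo-6-[(tert-butyldimethylsilyl)oxy]hexa-1,4-dien-3-ol | C=C[C@H](O)/C(Br)=C(\Br)CO[Si](C)(C)C(C)(C)C | intermediate
5 | (5S)-4-bromo-3-{[(tert-butyldimethylsilyl)oxy]methyl}-5-ethenylfuran-2(5H)-one | O=C1O[C@@H](C=C)C(Br)=C1CO[Si](C)(C)C(C)(C)C | intermediate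
6 | α-methylene-γ-butyrolactone | C=C1CCOC1=O | starting material
7 | (3S)-3-methyldihydrofuran-2(3H)-one | C[C@H]1CCOC1=O | intermediate
8 | 4-bromo-2-methylbut-1-ene | C=C(C)CCBr | starting material
9 | 3-methylbut-3-enyllithium | [Li]CCC(C)=C | intermediate
10 | (3S)-1-hydroxy-3,7-dimethyloct-7-en-4-one | OCC[C@H](C)C(=O)CCC(C)=C | intermediate
11 | (3S)-3,7-dimethyl-4-oxooct-7-enal | O=CC[C@H](C)C(=O)CCC(C)=C | intermediate
12 | (5S)-3-{[(tert-butyldimethylsilyl)oxy]methyl}-5-ethenyl-4-[(1R,3S)-1-hydroxy-3,7-dimethyl-4-oxooct-7-en-1-yl]furan-2(5H)-one | C=C[C@@H]1OC(=O)C(CO[Si](C)(C)C(C)(C)C)=C1[C@H](O)C[C@H](C)C(=O)CCC(C)=C | intermediate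
13 | (4Z,6S,8R,10S)-13-[(tert-butyldimethylsilyl)oxy]-8-hydroxy-1-oxogermacra-4,7(11)-dien-12,6-olide | O[C@@H]1C[C@H](C)C(=O)CC/C(C)=C\[C@@H]2OC(=O)C(CO[Si](C)(C)C(C)(C)C)=C21 | intermediate
14 | (4Z,6S,8R,10S)-13-[(tert-butyldimethylsilyl)oxy]-8-(methacryloyloxy)-1-oxogermacra-4,7(11)-dien-12,6-olide | C=C(C)C(=O)O[C@@H]1C[C@H](C)C(=O)CC/C(C)=C\[C@@H]2OC(=O)C(CO[Si](C)(C)C(C)(C)C)=C21 | intermediate
15 | (4Z,6S,8R,10S)-13-hydroxy-8-(methacryloyloxy)-1-oxogermacra-4,7(11)-dien-12,6-olide | C=C(C)C(=O)O[C@@H]1C[C@H](C)C(=O)CC/C(C)=C\[C@@H]2OC(=O)C(CO)=C21 | intermediate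
16 | (4Z,6S,8R,10S)-13-acetoxy-8-(methacryloyloxy)-1-oxogermacra-4,7(11)-dien-12,6-olide | C=C(C)C(=O)O[C@@H]1C[C@H](C)C(=O)CC/C(C)=C\[C@@H]2OC(=O)C(COC(C)=O)=C21 | intermediate
17 | C1 dioxirane of 16 (1,1-peroxy in place of the 1-oxo group) | C=C(C)C(=O)O[C@@H]1C[C@H](C)C3(OO3)CC/C(C)=C\[C@@H]2OC(=O)C(COC(C)=O)=C21 | intermediate
18 | (4S,5R,6R,8R,10S)-13-acetoxy-4,5-epoxy-8-(methacryloyloxy)-1-oxogermacr-7(11)-en-12,6-olide (C6 has the same spatial arrangement as in 13–16; only its descriptor changes) | C=C(C)C(=O)O[C@@H]1C[C@H](C)C(=O)CC[C@]2(C)O[C@@H]2[C@@H]2OC(=O)C(COC(C)=O)=C21 | target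

**Totals**
Total steps: 12. Longest linear sequence: 9 (steps 1–4, then 8–12); the second branch (steps 5–7) joins at step 8.

**Three steps most likely to fail**

Step 12 (proposed new transannular epoxidation). It may give the exo-face epoxide through bimolecular oxygen transfer, or the hindered ketone may not form its dioxirane. Fallback with known chemistry, setting out from 16 and returning at 18: treat 16 with NBS in aqueous THF at 0 °C. Bromonium forms on the open exo face and oxygen enters anti at the tertiary C4 from the ring interior, giving the bromohydrin F5 (which may sit as its 1,4-hemiketal). Ag2O in CH2Cl2 then lets the C4 oxygen displace bromide at C5 with inversion, so the epoxide oxygen ends on the interior face as in 18.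

Step 9 (ring-closing metathesis to the ten-membered ring). It may stall at the 1,1-disubstituted olefin or give oligomers. Fallback, setting out from 12 and returning at 13: tie the C8 hydroxyl and the C1 ketone together as the cyclic methyl ketal F3 (MeOH, CH(OMe)3, PPTS cat.). The tetrahydrofuran ring folds the chain and turns the macrocyclisation into closure of a bridged bicycle. Metathesis of F3 under the step 9 conditions gives the bridged ketal F4, and mild aqueous acid (PPTS, acetone–H2O) returns the hydroxy ketone 13.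

Step 8 (asymmetric Nozaki–Hiyama–Kishi coupling). Ligand control at C8 may be poor on this β-bromobutenolide. Fallback, setting out from 5 and 11 and returning at 14: run the coupling without chiral ligand (CrCl2, NiCl2 cat., DMSO–THF) and separate 12 from its C8 epimer F1. Take 12 on as in the route. Close F1 by the step 9 metathesis to the 8-epi macrocycle F2, then esterify F2 with inversion (methacrylic acid, PPh3, DIAD, toluene, 0 °C; Mitsunobu) to reach 14, so both epimers converge.

**Further compounds**
F1 | step 8 | (5S)-3-{[(tert-butyldimethylsilyl)oxy]methyl}-5-ethenyl-4-[(1S,3S)-1-hydroxy-3,7-dimethyl-4-oxooct-7-en-1-yl]furan-2(5H)-one (C8 epimer of 12) | C=C[C@@H]1OC(=O)C(CO[Si](C)(C)C(C)(C)C)=C1[C@@H](O)C[C@H](C)C(=O)CCC(C)=C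
F2 | step 8 | (4Z,6S,8S,10S)-13-[(tert-butyldimethylsilyl)oxy]-8-hydroxy-1-oxogermacra-4,7(11)-dien-12,6-olide (C8 epimer of 13) | O[C@H]1C[C@H](C)C(=O)CC/C(C)=C\[C@@H]2OC(=O)C(CO[Si](C)(C)C(C)(C)C)=C21
F3 | step 9 | cyclic methyl ketal of 12 (2-methoxytetrahydrofuran joining C8–O to C1, mixture at C1) | C=C[C@@H]1OC(=O)C(CO[Si](C)(C)C(C)(C)C)=C1[C@H]1C[C@H](C)C(OC)(CCC(C)=C)O1
F4 | step 9 | 1,8-epoxy-1-methoxy bridged ketal of 13 (mixture at C1) | COC12CC/C(C)=C\[C@@H]3OC(=O)C(CO[Si](C)(C)C(C)(C)C)=C3[C@H](O2)C[C@@H]1C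
F5 | step 12 | 5-bromo-4-hydroxy bromohydrin of 16 (C4–OH on the interior face, C5–Br on the exo face) | C=C(C)C(=O)O[C@@H]1C[C@H](C)C(=O)CC[C@](C)(O)[C@@H](Br)[C@@H]2OC(=O)C(COC(C)=O)=C21
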